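**Retrosynthetic overview**
1. Last step: pyranone ring C and furan ring D form together from a (Z)-aurone whose ring B has been oxidised to a p-quinone. A quinone oxygen adds to the aurone ketal carbon, then a cationic 1,2-acyl shift expands the benzofuran-3(2H)-one to the chromone, and the quinone ends as the 5'-OH phenol.
2. Aurone ⇐ aldol condensation of a tricyclic benzofuran-3(2H)-one (ring A with dihydropyran and prenyl) with 5-hydroxy-2,2-dimethyl-2H-chromene-6-carbaldehyde (ring B with its pyran).
3. Benzofuranone ⇐ aryl chloromethyl ketone ⇐ hexasubstituted ring A built on MOM-protected resorcinol: prenyl by directed lithiation, third oxygen by C–H borylation/oxidation, dihydropyran by enal annulation and hydrogenation, acyl group by a second directed lithiation.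
4. Ring B aldehyde ⇐ resorcinol by formylation and enal annulation.
5. Ring order: dihydropyran on ring A → furanone → (separately) pyran on ring B → union → pyranone C and furan D in the final ring expansion.

Assumption: the target has no stereocentre, so the achiral constitution drawn is the single compound to be made; the only stereo-element on the way is the (Z) double bond of the aurone.
Assumption: 1,3-bis(methoxymethoxy)benzene (resorcinol carrying two MOM protecting groups) is bought.

**Route**

Step 1
Reactants: 1 1,3-bis(methoxymethoxy)benzene; 2 1-bromo-3-methylbut-2-ene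
Product: 3 1,3-bis(methoxymethoxy)-2-(3-methylbut-2-en-1-yl)benzene
Conditions: n-BuLi, THF, 0 °C → rt; CuI (10 mol%), then 2, −78 °C → rt
Reagents that add atoms: none
Why: Directed ortho-metalation, in which the two MOM ethers jointly direct lithiation to the carbon between them, followed by copper-mediated SN2 coupling with the allylic bromide, fixes the prenyl group between the two oxygens that end as O-1 and 7-OH of the target.

Step 2
Reactants: 3 1,3-bis(methoxymethoxy)-2-(3-methylbut-2-en-1-yl)benzene
Product: 5 3,5-bis(methoxymethoxy)-4-(3-methylbut-2-en-1-yl)phenol, via aryl pinacol boronate 4 (not isolated)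
Conditions: [Ir(OMe)(cod)]2 (1.5 mol%), 4,4'-di-tert-butyl-2,2'-bipyridine (3 mol%), B2pin2 (1.0 equiv), THF, 80 °C; then NaOH (aq.), H2O2 (30%), 0 → 25 °C
Reagents that add atoms: bis(pinacolato)diboron, CC1(C)OB(OC1(C)C)B1OC(C)(C)C(C)(C)O1 (boron group of 4 only); hydrogen peroxide, OO (phenol oxygen of 5)
Why: Sterically controlled iridium-catalysed aromatic C–H borylation reaches only the one C–H with no ortho substituent (para to the prenyl group), and the standard alkaline peroxide oxidation of the aryl boronate turns it into the third ring oxygen without touching the trisubstituted alkene.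

Step 3
Reactants: 5 3,5-bis(methoxymethoxy)-4-(3-methylbut-2-en-1-yl)phenol; 6 3-methylbut-2-enal
Product: 7 5,7-bis(methoxymethoxy)-2,2-dimethyl-6-(3-methylbut-2-en-1-yl)-2H-chromene
Conditions: Ti(OEt)4 (1.0 equiv), toluene, reflux (EtOH distilled off); then 6, reflux
Reagents that add atoms: none
Why: Titanium-phenoxide-templated ortho-selective condensation of a phenol with an enal (aldol-type C-alkylation, dehydration to an ortho-quinone methide and oxa-6π ring closure) gives the 2H-chromene, and because the two ortho positions of 5 are equivalent only one regioisomer can form.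

Step 4
Reactants: 7 5,7-bis(methoxymethoxy)-2,2-dimethyl-6-(3-methylbut-2-en-1-yl)-2H-chromene
Product: 8 5,7-bis(methoxymethoxy)-2,2-dimethyl-6-(3-methylbut-2-en-1-yl)chromane
Conditions: H2 (4 atm), RhCl(PPh3)3 (5 mol%), benzene/EtOH 1:1, 40 °C
Reagents that add atoms: none
Why: Homogeneous hydrogenation with RhCl(PPh3)3 reduces the cis-disubstituted styrene-type double bond of the chromene much faster than the trisubstituted prenyl double bond, which gives the saturated dihydropyran ring of the target while keeping the prenyl group.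

Step 5
Reactants: 8 5,7-bis(methoxymethoxy)-2,2-dimethyl-6-(3-methylbut-2-en-1-yl)chromane; 9 2-chloro-N-methoxy-N-methylacetamide
Product: 10 2-chloro-1-[5,7-bis(methoxymethoxy)-2,2-dimethyl-6-(3-methylbut-2-en-1-yl)chroman-8-yl]ethan-1-one
Conditions: n-BuLi, TMEDA, THF, −10 → 0 °C; then 9, −78 → −20 °C; aq. NH4Cl
Reagents that add atoms: none
Why: Directed ortho-metalation at the only aromatic C–H left (between the MOM ether and the ring oxygen) followed by Weinreb-amide acylation, whose stable tetrahedral adduct prevents over-addition, installs the chloromethyl ketone without any acid.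

Step 6
Reactants: 10 2-chloro-1-[5,7-bis(methoxymethoxy)-2,2-dimethyl-6-(3-methylbut-2-en-1-yl)chroman-8-yl]ethan-1-one
Product: 12 5-hydroxy-2,2-dimethyl-6-(3-methylbut-2-en-1-yl)-3,4-dihydro-2H-furo[2,3-h]chromen-9(8H)-one, via dihydroxy chloroketone 11 (not isolated)
Conditions: 2 M HCl in MeOH, 25 °C; then NaOAc (excess), MeOH, 65 °C
Reagents that add atoms: none
Why: Acid-catalysed methanolysis of the MOM acetals, mild enough for an ortho-prenyl phenol, frees the ortho-hydroxy chloromethyl ketone, which on buffering with acetate closes by intramolecular Williamson etherification to the benzofuran-3(2H)-one, and since only one hydroxy group is ortho to the ketone the ring can close in one way only.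

Step 7
Reactants: 13 resorcinol
Product: 14 2,4-dihydroxybenzaldehyde
Conditions: POCl3, DMF, MeCN, −15 °C → rt; then H2O, 50 °C
Reagents that add atoms: N,N-dimethylformamide, CN(C)C=O (formyl carbon); water, O (formyl oxygen)
Why: Vilsmeier–Haack formylation of resorcinol goes para to one hydroxy group and ortho to the other and is the established route to this aldehyde.

Step 8
Reactants: 14 2,4-dihydroxybenzaldehyde; 6 3-methylbut-2-enal
Product: 15 5-hydroxy-2,2-dimethyl-2H-chromene-6-carbaldehyde
Conditions: Ca(OH)2, MeOH, 25 °C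
Reagents that add atoms: none
Why: Base-mediated chromenylation (aldol-type attack by the carbon between the two oxygens, dehydration and oxa-6π closure through the non-chelated 4-OH) is known to give the angular 5-hydroxychromene-6-carbaldehyde from this aldehyde.

Step 9
Reactants: 12 5-hydroxy-2,2-dimethyl-6-(3-methylbut-2-en-1-yl)-3,4-dihydro-2H-furo[2,3-h]chromen-9(8H)-one; 15 5-hydroxy-2,2-dimethyl-2H-chromene-6-carbaldehyde
Product: 16 (8Z)-5-hydroxy-8-[(5-hydroxy-2,2-dimethyl-2H-chromen-6-yl)methylidene]-2,2-dimethyl-6-(3-methylbut-2-en-1-yl)-3,4-dihydro-2H-furo[2,3-h]chromen-9(8H)-one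
Conditions: KOH (50% aq.), MeOH, 60 °C, under Ar
Reagents that add atoms: none
Why: Aldol condensation of the acidic methylene of the benzofuranone with the aldehyde (the standard aurone synthesis) works on unprotected phenols and gives the thermodynamically preferred (Z)-aurone.

Step 10
Reactants: 16 (8Z)-5-hydroxy-8-[(5-hydroxy-2,2-dimethyl-2H-chromen-6-yl)methylidene]-2,2-dimethyl-6-(3-methylbut-2-en-1-yl)-3,4-dihydro-2H-furo[2,3-h]chromen-9(8H)-one
Product: 18 target coumaronochromone CNP0081330.0, via quinone aurone 17 (not isolated)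
Conditions: ON(SO3K)2 (2.5 equiv), KH2PO4 (aq.), Bu4NHSO4 (cat.), CH2Cl2/H2O, 0 → 25 °C; organic phase dried, then (CF3)2CHOH added (1:1), pyridinium p-toluenesulfonate (10 mol%), 25 °C
Reagents that add atoms: potassium nitrosodisulfonate, [K+].[K+].[O-]S(=O)(=O)N([O])S(=O)(=O)[O-] (the oxygen that ends as the 5'-OH)
Why: Proposed new method: Teuber oxidation converts the para-unsubstituted ring B phenol of 16 into the 2-alkoxy-p-quinone 17, and in (CF3)2CHOH with mild acid, protonation of the quinone carbonyl next to the alkoxy carbon makes the aurone ketal carbon an oxocarbenium ion that is captured by the other quinone oxygen (the ring-closing half of the known acid-promoted quinone–enol ether benzofuran annulation) to give a spiroketal with a benzylic cation, whereupon a cationic 1,2-shift of the acyl carbon from the ketal carbon to that cation expands the furanone to the pyranone and leaves a cation stabilised by two oxygens that loses a proton to the aromatic benzofuran, so that 17 isomerises redox-neutrally to 18 with the 5'-OH in place; the closest known reactions are the Lewis-acid 1,2-acyl shift of chalcone and aurone epoxides (semipinacol type) and quinone–enol ether annulations.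

**Compound list**
1 | 1,3-bis(methoxymethoxy)benzene | COCOc1cccc(OCOC)c1 | starting material
2 | 1-bromo-3-methylbut-2-ene (prenyl bromide) | CC(C)=CCBr | starting material
3 | 1,3-bis(methoxymethoxy)-2-(3-methylbut-2-en-1-yl)benzene | COCOc1cccc(OCOC)c1CC=C(C)C | intermediate
4 | 2-[3,5-bis(methoxymethoxy)-4-(3-methylbut-2-en-1-yl)phenyl]-4,4,5,5-tetramethyl-1,3,2-dioxaborolane | COCOc1cc(B2OC(C)(C)C(C)(C)O2)cc(OCOC)c1CC=C(C)C | intermediate
5 | 3,5-bis(methoxymethoxy)-4-(3-methylbut-2-en-1-yl)phenol | COCOc1cc(O)cc(OCOC)c1CC=C(C)C | intermediate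
6 | 3-methylbut-2-enal | CC(C)=CC=O | starting material
7 | 5,7-bis(methoxymethoxy)-2,2-dimethyl-6-(3-methylbut-2-en-1-yl)-2H-chromene | CC1(C)C=Cc2c(OCOC)c(CC=C(C)C)c(OCOC)cc2O1 | intermediate
8 | 5,7-bis(methoxymethoxy)-2,2-dimethyl-6-(3-methylbut-2-en-1-yl)chromane | CC1(C)CCc2c(OCOC)c(CC=C(C)C)c(OCOC)cc2O1 | intermediate
9 | 2-chloro-N-methoxy-N-methylacetamide | CON(C)C(=O)CCl | starting material
10 | 2-chloro-1-[5,7-bis(methoxymethoxy)-2,2-dimethyl-6-(3-methylbut-2-en-1-yl)chroman-8-yl]ethan-1-one | O=C(CCl)c1c(OCOC)c(CC=C(C)C)c(OCOC)c2CCC(C)(C)Oc12 | intermediate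
11 | 2-chloro-1-[5,7-dihydroxy-2,2-dimethyl-6-(3-methylbut-2-en-1-yl)chroman-8-yl]ethan-1-one | O=C(CCl)c1c(O)c(CC=C(C)C)c(O)c2CCC(C)(C)Oc12 | intermediate
12 | 5-hydroxy-2,2-dimethyl-6-(3-methylbut-2-en-1-yl)-3,4-dihydro-2H-furo[2,3-h]chromen-9(8H)-one (benzofuran-3(2H)-one with 6-OH, 7-prenyl and a 2,2-dimethyldihydropyran fused through 4-O and C-5) | O=C1COc2c(CC=C(C)C)c(O)c3CCC(C)(C)Oc3c12 | intermediate
13 | resorcinol (benzene-1,3-diol) | Oc1cccc(O)c1 | starting material
14 | 2,4-dihydroxybenzaldehyde | O=Cc1ccc(O)cc1O | intermediate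
15 | 5-hydroxy-2,2-dimethyl-2H-chromene-6-carbaldehyde | O=Cc1ccc2OC(C)(C)C=Cc2c1O | intermediate
16 | (8Z)-5-hydroxy-8-[(5-hydroxy-2,2-dimethyl-2H-chromen-6-yl)methylidene]-2,2-dimethyl-6-(3-methylbut-2-en-1-yl)-3,4-dihydro-2H-furo[2,3-h]chromen-9(8H)-one | O=C1/C(=C/c2ccc3OC(C)(C)C=Cc3c2O)Oc2c(CC=C(C)C)c(O)c3CCC(C)(C)Oc3c12 | intermediate
17 | (8Z)-8-[(2,2-dimethyl-5,8-dioxo-5,8-dihydro-2H-chromen-6-yl)methylidene]-5-hydroxy-2,2-dimethyl-6-(3-methylbut-2-en-1-yl)-3,4-dihydro-2H-furo[2,3-h]chromen-9(8H)-one | O=C1/C(=C/C2=CC(=O)C3=C(C=CC(C)(C)O3)C2=O)Oc2c(CC=C(C)C)c(O)c3CCC(C)(C)Oc3c12 | intermediate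
18 | CNP0081330.0: coumaronochromone (benzofuran fused through its 2,3-bond to the 2,3-bond of a chromen-4-one); chromone ring A carries a 2,2-dimethyl-3,4-dihydro-2H-pyran fused through 5-O and C-6, 7-OH and 8-(3-methylbut-2-en-1-yl); benzofuran ring B carries 5'-OH and a 2,2-dimethyl-2H-pyran fused through C-3' and 4'-O; achiral | CC(C)=CCc1c(O)c2c(c3c(=O)c4c(oc13)oc1c3c(c(O)cc14)OC(C)(C)C=C3)OC(C)(C)CC2 | target

**Totals and risks**
Total step count: 10. Longest linear sequence: 8 steps (1 → 3 → 5 → 7 → 8 → 10 → 12 → 16 → 18); ring B takes 2 steps (13 → 14 → 15).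

Three steps most likely to fail:

Step 10 (the proposed new cascade). The quinone 17 could be trapped by nucleophiles or decompose before the acyl shift, and the Teuber oxidation of a phenol carrying the aurone may be slow. The fallback uses known chemistry, gives up the ring expansion, sets out from 8 and comes back at 18. Lithiation of 8 as in step 5 and quenching with N-methoxy-N-methylacetamide give 1-[5,7-bis(methoxymethoxy)-2,2-dimethyl-6-(3-methylbut-2-en-1-yl)chroman-8-yl]ethan-1-one F1. Then 2 M HCl in MeOH frees 1-[5,7-dihydroxy-2,2-dimethyl-6-(3-methylbut-2-en-1-yl)chroman-8-yl]ethan-1-one F2, and Me2NCH(OMe)2 (toluene, 80 °C) gives the enaminone (2E)-1-[5,7-dihydroxy-2,2-dimethyl-6-(3-methylbut-2-en-1-yl)chroman-8-yl]-3-(dimethylamino)prop-2-en-1-one F3. For ring B, cyclohexane-1,3-dione and 6 (pyridine, 110 °C) give 2,2-dimethyl-7,8-dihydro-2H-chromen-5(6H)-one F4. DDQ (dioxane, reflux) aromatises it to 2,2-dimethyl-2H-chromen-5-ol F5, and ON(SO3K)2 oxidises that to 2,2-dimethyl-2H-chromene-5,8-dione F6. F3 and F6 in AcOH at 25 °C react by conjugate addition of the enaminone carbon to the quinone carbon para to the alkoxy carbon, then chromone closure with loss of dimethylamine (the classical behaviour of enaminones toward p-quinones). This gives the 2',5'-dihydroxyisoflavone 9-(5,8-dihydroxy-2,2-dimethyl-2H-chromen-6-yl)-5-hydroxy-2,2-dimethyl-6-(3-methylbut-2-en-1-yl)-3,4-dihydro-2H,10H-pyrano[2,3-f]chromen-10-one F7. DDQ (dioxane, 25 °C), the established cyclodehydrogenation of 2'-hydroxyisoflavones, then closes the furan ring to 18.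

Step 4 (hydrogenating the hindered chromene double bond without touching the prenyl group). The fallback removes the selectivity question by making the dihydropyran before the prenyl group exists; it sets out from 1 and comes back at 8. Borylation and oxidation of 1 under the conditions of step 2 pass through 2-[3,5-bis(methoxymethoxy)phenyl]-4,4,5,5-tetramethyl-1,3,2-dioxaborolane F8 to 3,5-bis(methoxymethoxy)phenol F9. Ti(OEt)4 and 6 as in step 3 give 5,7-bis(methoxymethoxy)-2,2-dimethyl-2H-chromene F10, and H2 over Pd/C (EtOAc, 25 °C) gives 5,7-bis(methoxymethoxy)-2,2-dimethylchromane F11. Lithiation with n-BuLi (THF, 0 °C) between the two MOM ethers, then CuI and 2, gives 8.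

Step 3 (enal annulation on a hindered mono-phenol carrying acid-sensitive MOM groups). The fallback builds the chromene by a propargyl ether rearrangement; it sets out from 5 and comes back at 7. Alkylation of 5 with 3-chloro-3-methylbut-1-yne (K2CO3, KI, CuI cat., acetone, reflux) gives the aryl propargyl ether 1,3-bis(methoxymethoxy)-5-[(2-methylbut-3-yn-2-yl)oxy]-2-(3-methylbut-2-en-1-yl)benzene F12. Heating in N,N-diethylaniline at 190 °C (propargyl Claisen rearrangement, hydrogen shift and oxa-6π closure) gives 7.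

**Further compounds**
F1 | step 10 | 1-[5,7-bis(methoxymethoxy)-2,2-dimethyl-6-(3-methylbut-2-en-1-yl)chroman-8-yl]ethan-1-one | CC(=O)c1c(OCOC)c(CC=C(C)C)c(OCOC)c2CCC(C)(C)Oc12
F2 | step 10 | 1-[5,7-dihydroxy-2,2-dimethyl-6-(3-methylbut-2-en-1-yl)chroman-8-yl]ethan-1-one | CC(=O)c1c(O)c(CC=C(C)C)c(O)c2CCC(C)(C)Oc12
F3 | step 10 | (2E)-1-[5,7-dihydroxy-2,2-dimethyl-6-(3-methylbut-2-en-1-yl)chroman-8-yl]-3-(dimethylamino)prop-2-en-1-one | CN(C)/C=C/C(=O)c1c(O)c(CC=C(C)C)c(O)c2CCC(C)(C)Oc12
F4 | step 10 | 2,2-dimethyl-7,8-dihydro-2H-chromen-5(6H)-one | CC1(C)C=CC2=C(O1)CCCC2=O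
F5 | step 10 | 2,2-dimethyl-2H-chromen-5-ol | CC1(C)C=Cc2c(O)cccc2O1
F6 | step 10 | 2,2-dimethyl-2H-chromene-5,8-dione | CC1(C)C=CC2=C(O1)C(=O)C=CC2=O
F7 | step 10 | 9-(5,8-dihydroxy-2,2-dimethyl-2H-chromen-6-yl)-5-hydroxy-2,2-dimethyl-6-(3-methylbut-2-en-1-yl)-3,4-dihydro-2H,10H-pyrano[2,3-f]chromen-10-one | O=c1c(-c2cc(O)c3OC(C)(C)C=Cc3c2O)coc2c(CC=C(C)C)c(O)c3CCC(C)(C)Oc3c12
F8 | step 4 | 2-[3,5-bis(methoxymethoxy)phenyl]-4,4,5,5-tetramethyl-1,3,2-dioxaborolane | COCOc1cc(OCOC)cc(c1)B1OC(C)(C)C(C)(C)O1
F9 | step 4 | 3,5-bis(methoxymethoxy)phenol | COCOc1cc(O)cc(OCOC)c1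
F10 | step 4 | 5,7-bis(methoxymethoxy)-2,2-dimethyl-2H-chromene | CC1(C)C=Cc2c(OCOC)cc(OCOC)cc2O1
F11 | step 4 | 5,7-bis(methoxymethoxy)-2,2-dimethylchromane | CC1(C)CCc2c(OCOC)cc(OCOC)cc2O1
F12 | step 3 | 1,3-bis(methoxymethoxy)-5-[(2-methylbut-3-yn-2-yl)oxy]-2-(3-methylbut-2-en-1-yl)benzene | COCOc1cc(OC(C)(C)C#C)cc(OCOC)c1CC=C(C)C
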